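Your next flask gets one change, so choose it now: more catalyst, faster transfer, or a higher saturation of the gas phase.

common to all: starting material 0.20 M; gas phase 34 mM (held)

|  | catalyst | remark | time |
|---|---|---|---|
| teal | 28 mM | run made earlier |  |
| ochre | 44 mM | run made earlier |  |
| flask | 20 mM |  | 15 min |

| run | time / min | product / % |
|---|---|---|
| teal | 1.50 | 15 |
| teal | 4.00 | 31 |
| teal | 8.00 | 52 |
| teal | 12.0 | 66 |
| ochre | 1.00 | 14 |
| ochre | 2.00 | 28 |
| ochre | 5.00 | 51 |
| ochre | 12.0 | 74 |

(standard deviation of a reading: 2 percentage points)

1. amount of product at 15 min, in percent of the starting material charged
2. the change that raises the amount of product at 15 min, in percent of the starting material charged most ("none" if none brings more than 2 percentage points) (winter / midnight / autumn / none)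
3. amount of product at 15 min, in percent of the starting material charged, after midnight

- winter: doubling the amount of catalyst, all else as stated
- midnight: doubling the transfer coefficient of the gas phase, all else as stated
- autumn: doubling the saturation concentration of gas phase, all else as stated

- at the start none of the gas is dissolved
- what was read earlier has a scatter of 2 percentage points, one standard deviation
- candidate steps: gas phase <-> dissolved gas; starting material + dissolved gas + catalyst <-> catalyst + product

Put both runs on one clock. Your flask's 15 min on 20 mM count as 10.7 min of teal, and that figure is its teal time, the minutes of a run multiplied by its catalyst and divided by teal's catalyst.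

Test the clock first. Ochre at 5.00 min has a teal time of 7.86 min, about the same as teal's 8.00 min, and it reads 51% against 52%. So I take product as following teal time and join the two teal readings on either side of the flask:

y ≈ 52% + (66% − 52%) × (10.7 min − 8.00 min) / (12.0 min − 8.00 min) = 61.5%

Doubled catalyst gives the flask a teal time of 21.4 min, and ochre's last reading is 74% at a teal time of 18.9 min, so I expect a gain near 12 percentage points. Dissolved gas is a reactant in the catalysed step, so doubled saturation should speed its forward run likewise and also push its end further. Charge that one. Faster transfer I expect to add less than 2 points.

The forecast gives 60%, a little below my figure, with autumn as the best change and 61% after midnight, on the ground that “gas transfer is not limiting”.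

The flask gives 63.8%, and 65.4% after midnight. The gains are 19 points for autumn, 9.4 points for winter and 1.6 points for midnight, so the best change is autumn.

    gas phase ⇌ dissolved gas, rate k1*(csat - [dissolved gas]) (kL = 2.80 min⁻¹)
    starting material + dissolved gas + catalyst ⇌ catalyst + product (K = 91.0 L mol⁻¹, k = 160 L² mol⁻² min⁻¹)

At its teal time of 10.7 min the flask stands 2.3 points above my join. By 15 min the transfer could deliver 714% of the charge into a solution kept empty, far more than the 63.8% of product formed. In the flask, dissolved gas stands at 0.0328 M at 15.0 min, against a saturation of 34 mM. On the same clock, the doubled-catalyst flask at a teal time of 21.4 min gives 73.2%, and ochre read 74% at a teal time of 18.9 min.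

(The data come from a simulation for an exercise.)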